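**Retrosynthetic overview**

1. The last bond made is the CH2 link between C4 of the acyl-triketone ring and the cyclopentane. It is formed by Knoevenagel condensation/transfer hydrogenation of the ring-complete triketone with a β-hydroxy aldehyde that carries all three cyclopentane stereocentres (chiral pool: (4S)-limonene oxide).
2. The six-membered ring is formed from a five-membered one. Ring carbon C2, with its 3-methylbutanoyl group, is inserted as an acyldiazomethane carbon into the C–C bond of the vicinal diketone of a cyclopentane-1,2,4-trione (1,2-carbon shift, loss of N2).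
3. The enabling feature is that C2 lies between two ring carbonyl carbons, C1 and C3 (a 2-acyl-1,3-dione). C1 and C3 can therefore be the adjacent carbonyls of a five-membered ring that already holds C4, C5 and the quaternary carbon C6 (methyl, prenyl); C6 is a spectator of the shift.
4. The quaternary stereocentre is set before the ring enlargement by ketoreductase desymmetrisation of 2-methyl-2-prenylcyclopentane-1,3-dione. α-Hydroxylation and oxidation then give the trione.
5. Ring order: five-membered dione (bought) → six-membered ring by enlargement → terpene cyclopentane (closed separately by aldol condensation) attached last.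

Key step: step 7

Remark: cyclic tri- and tetracarbonyl compounds are drawn in one enol form only; (4S)-limonene 1,2-oxide (cis/trans mixture) is taken as commercial, otherwise one epoxidation of (S)-limonene precedes step 8.

**Route**

Step 1
Reactants: 1 2-methylcyclopentane-1,3-dione; 2 1-bromo-3-methylbut-2-ene (prenyl bromide)
Product: 3 2-methyl-2-(3-methylbut-2-en-1-yl)cyclopentane-1,3-dione
Conditions: NaOH (1 M aq), 25 °C
Reagents that add atoms: none
Why: C-alkylation of the enolate of a cyclic 1,3-dione in water, the standard access to 2,2-disubstituted cyclopentane-1,3-diones; the product is prochiral and no stereocentre is formed.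

Step 2
Reactants: 3 2-methyl-2-(3-methylbut-2-en-1-yl)cyclopentane-1,3-dione
Product: 4 (2S,3S)-3-hydroxy-2-methyl-2-(3-methylbut-2-en-1-yl)cyclopentan-1-one
Conditions: ketoreductase (NADPH-dependent alcohol dehydrogenase), NADP+ (cat.), i-PrOH, phosphate buffer pH 7, DMSO (5%), 30 °C
Reagents that add atoms: none
Why: Enzymatic desymmetrisation by a ketoreductase, which reduces one of the two enantiotopic carbonyl groups; the active site fixes the quaternary carbon as S (and the carbinol as S), the sense known for microbial reduction of 2-allyl-2-methylcyclopentane-1,3-dione.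

Step 3
Reactants: 4 (2S,3S)-3-hydroxy-2-methyl-2-(3-methylbut-2-en-1-yl)cyclopentan-1-one
Product: 5 (2S,3S)-3,5-dihydroxy-2-methyl-2-(3-methylbut-2-en-1-yl)cyclopentan-1-one (both C5 epimers)
Conditions: KN(SiMe3)2 (2.3 equiv), THF, −78 °C; 3-phenyl-2-(phenylsulfonyl)oxaziridine, −78 °C; AcOH
Reagents that add atoms: 3-phenyl-2-(phenylsulfonyl)oxaziridine, O=S(=O)(c1ccccc1)N1OC1c1ccccc1
Why: Enolate hydroxylation with an N-sulfonyloxaziridine (Davis oxidation); the alkoxide–enolate can only form towards C5 because C2 is quaternary, and the configuration of the new carbinol is irrelevant since it is oxidised in step 4.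

Step 4
Reactants: 5 (2S,3S)-3,5-dihydroxy-2-methyl-2-(3-methylbut-2-en-1-yl)cyclopentan-1-one
Product: 6 (5S)-2-hydroxy-5-methyl-5-(3-methylbut-2-en-1-yl)cyclopent-2-ene-1,4-dione [enol of (3S)-3-methyl-3-prenylcyclopentane-1,2,4-trione]
Conditions: Dess–Martin periodinane (2.6 equiv), CH2Cl2, 0 → 25 °C
Reagents that add atoms: none
Why: Dess–Martin oxidation of both secondary alcohols gives the 1,2,4-trione, which enolises to the vinylogous acid; the quaternary centre stays defined because the oxygen introduced in step 3 makes its two flanking carbonyls constitutionally different at every stage.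

Step 5
Reactants: 6 (5S)-2-hydroxy-5-methyl-5-(3-methylbut-2-en-1-yl)cyclopent-2-ene-1,4-dione
Product: 7 (5S)-2-[(tert-butyldimethylsilyl)oxy]-5-methyl-5-(3-methylbut-2-en-1-yl)cyclopent-2-ene-1,4-dione
Conditions: TBSCl, Et3N, DMAP (cat.), CH2Cl2, 0 °C
Reagents that add atoms: tert-butyldimethylsilyl chloride, CC(C)(C)[Si](C)(C)Cl
Why: O-silylation of the acidic enol removes the proton that would quench the diazoketone in step 7 and leaves C1 as the only carbonyl that is not a vinylogous ester.

Step 6
Reactants: 8 3-methylbutanoyl chloride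
Product: 9 1-diazo-4-methylpentan-2-one
Conditions: TMSCHN2 (2 M in hexanes), MeCN/THF, 0 → 25 °C
Reagents that add atoms: (trimethylsilyl)diazomethane, C[Si](C)(C)C=[N+]=[N-]
Why: Acylation of a diazomethane equivalent by an acid chloride (first stage of the Arndt–Eistert sequence) gives the α-diazoketone, chloride removing the silyl group as chlorotrimethylsilane.

Step 7
Reactants: 7 (5S)-2-[(tert-butyldimethylsilyl)oxy]-5-methyl-5-(3-methylbut-2-en-1-yl)cyclopent-2-ene-1,4-dione; 9 1-diazo-4-methylpentan-2-one
Product: 11 (6S)-3,5-dihydroxy-6-methyl-2-(3-methylbutanoyl)-6-(3-methylbut-2-en-1-yl)cyclohexa-2,4-dien-1-one, via silyl enol ether 10 (not isolated)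
Conditions: BF3·OEt2 (1.2 equiv), CH2Cl2, −78 → −20 °C; then HCl (1 M aq), THF, 0 °C
Reagents that add atoms: none
Why: Proposed new method: BF3 activates the cross-conjugated ketone C1 of 7 (C4 is deactivated as a vinylogous silyl ester), the diazo carbon of 9 adds to it, and the β-diazonium alkoxide loses N2 with a 1,2-shift of ring carbon C2 from C1 to the former diazo carbon, so that the acyl-bearing carbon is inserted into the C1–C2 bond. The closest known reactions are the Lewis acid-promoted Tiffeneau–Demjanov-type homologation of ketones with α-diazo carbonyl compounds and the enlargement of cyclic vicinal diketones by diazoalkanes with acyl shift; new is the use of an acyldiazomethane on the enol ether of a cyclopentane-1,2,4-trione. The six-membered ring is not closed by a new ring-forming bond but arises by ring enlargement (1,2-carbon shift) of the five-membered ring, giving the 2-acyl-1,3-dione 10, whose silyl group is hydrolysed in the same flask. No new stereocentre is formed (the inserted carbon is enolised) and the quaternary carbon is a spectator, so the S configuration from step 2 is carried over. The step needs addition at C1 rather than C4 and migration of C2 rather than of the quaternary carbon C5: the first is secured by the vinylogous ester character of C4, the second by the conformation of the adduct, in which the acyl group avoids the quaternary carbon so that N2 stands anti to the flat sp2 carbon C2, whose silyloxy lone pair also supports the shift.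

Step 8
Reactants: 12 (4S)-1-methyl-4-(prop-1-en-2-yl)-7-oxabicyclo[4.1.0]heptane [(4S)-limonene 1,2-oxide, cis/trans mixture]
Product: 14 (3S)-6-oxo-3-(prop-1-en-2-yl)heptanal, via limonene-1,2-diol 13 (not isolated)
Conditions: H5IO6, THF/H2O, 0 → 25 °C
Reagents that add atoms: water, O
Why: Acid-promoted epoxide hydrolysis followed by Malaprade glycol cleavage opens the six-membered ring; both epoxide diastereomers converge and the chiral-pool stereocentre is not touched.

Step 9
Reactants: 14 (3S)-6-oxo-3-(prop-1-en-2-yl)heptanal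
Product: 16 (5R)-2-methyl-5-(prop-1-en-2-yl)cyclopent-1-ene-1-carbaldehyde, via aldol adduct 15 (not isolated)
Conditions: piperidine (cat.), AcOH (cat.), toluene, 60 °C
Reagents that add atoms: none
Why: Intramolecular aldol condensation (the enamine of the aldehyde adds to the methyl ketone in a 5-exo-trig closure, then water is lost) gives the conjugated cyclopentene carbaldehyde; the existing stereocentre is not involved.

Step 10
Reactants: 16 (5R)-2-methyl-5-(prop-1-en-2-yl)cyclopent-1-ene-1-carbaldehyde
Product: 17 (1R,2R,5S)-5-methyl-2-(prop-1-en-2-yl)-6-oxabicyclo[3.1.0]hexane-1-carbaldehyde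
Conditions: H2O2 (30% aq), NaOH (cat.), MeOH, 0 °C
Reagents that add atoms: hydrogen peroxide, OO
Why: Weitz–Scheffer nucleophilic epoxidation touches only the electron-poor enal double bond; after reversible hydroperoxide addition the ring closes on the face opposite the neighbouring isopropenyl group, which sets both epoxide carbons by substrate control.

Step 11
Reactants: 17 (1R,2R,5S)-5-methyl-2-(prop-1-en-2-yl)-6-oxabicyclo[3.1.0]hexane-1-carbaldehyde
Product: 18 (1R,2S,5S)-2-hydroxy-2-methyl-5-(prop-1-en-2-yl)cyclopentane-1-carbaldehyde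
Conditions: SmI2 (2.2 equiv), THF/MeOH, −90 °C, then 0 °C
Reagents that add atoms: none
Why: Single-electron reductive opening of an α,β-epoxy carbonyl compound by SmI2 (established for epoxy ketones and esters) cleaves only the Cα–O bond, so the tertiary alcohol keeps the epoxide configuration; the epimerisable α-centre should settle trans to the isopropenyl group and cis to the hydroxyl group under thermodynamic control.

Step 12
Reactants: 11 (6S)-3,5-dihydroxy-6-methyl-2-(3-methylbutanoyl)-6-(3-methylbut-2-en-1-yl)cyclohexa-2,4-dien-1-one; 18 (1R,2S,5S)-2-hydroxy-2-methyl-5-(prop-1-en-2-yl)cyclopentane-1-carbaldehyde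
Product: 20 (6S)-3,5-dihydroxy-4-{[(1R,2S,5S)-2-hydroxy-2-methyl-5-(prop-1-en-2-yl)cyclopentyl]methyl}-6-methyl-2-(3-methylbutanoyl)-6-(3-methylbut-2-en-1-yl)cyclohexa-2,4-dien-1-one, via alkylidene triketone 19 (not isolated)
Conditions: Hantzsch ester (diethyl 2,6-dimethyl-1,4-dihydropyridine-3,5-dicarboxylate), L-proline (cat.), CH2Cl2, 25 °C
Reagents that add atoms: none
Why: Organocatalytic reductive alkylation (Knoevenagel condensation at C4, the only free ring carbon, then transfer hydrogenation of the alkylidene triketone) forms the CH2 link; no stereocentre is created, the cyclopentane centres come from 18 (its α-centre held trans by thermodynamic preference) and the quaternary centre from 11.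

**Compound list**

1 | 2-methylcyclopentane-1,3-dione | CC1C(=O)CCC1=O | starting material
2 | 1-bromo-3-methylbut-2-ene | CC(C)=CCBr | starting material
3 | 2-methyl-2-(3-methylbut-2-en-1-yl)cyclopentane-1,3-dione | CC(C)=CCC1(C)C(=O)CCC1=O | intermediate
4 | (2S,3S)-3-hydroxy-2-methyl-2-(3-methylbut-2-en-1-yl)cyclopentan-1-one | O[C@@H]1[C@](C)(CC=C(C)C)C(=O)CC1 | intermediate
5 | (2S,3S)-3,5-dihydroxy-2-methyl-2-(3-methylbut-2-en-1-yl)cyclopentan-1-one (C5 epimers) | O[C@@H]1[C@](C)(CC=C(C)C)C(=O)C(O)C1 | intermediate
6 | (5S)-2-hydroxy-5-methyl-5-(3-methylbut-2-en-1-yl)cyclopent-2-ene-1,4-dione | OC1=CC(=O)[C@](C)(CC=C(C)C)C1=O | intermediate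
7 | (5S)-2-[(tert-butyldimethylsilyl)oxy]-5-methyl-5-(3-methylbut-2-en-1-yl)cyclopent-2-ene-1,4-dione | CC(C)(C)[Si](C)(C)OC1=CC(=O)[C@](C)(CC=C(C)C)C1=O | intermediate
8 | 3-methylbutanoyl chloride | CC(C)CC(=O)Cl | starting material
9 | 1-diazo-4-methylpentan-2-one | CC(C)CC(=O)C=[N+]=[N-] | intermediate
10 | tert-butyldimethylsilyl enol ether of 11 at the C3 oxygen (quaternary carbon as in 11; one enol form drawn) | CC(C)CC(=O)C1=C(O)[C@@](C)(CC=C(C)C)C(=O)C=C1O[Si](C)(C)C(C)(C)C | intermediate
11 | (6S)-3,5-dihydroxy-6-methyl-2-(3-methylbutanoyl)-6-(3-methylbut-2-en-1-yl)cyclohexa-2,4-dien-1-one | CC(C)CC(=O)C1=C(O)C=C(O)[C@](C)(CC=C(C)C)C1=O | intermediate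
12 | (4S)-1-methyl-4-(prop-1-en-2-yl)-7-oxabicyclo[4.1.0]heptane (cis/trans mixture) | C=C(C)[C@@H]1CC2OC2(C)CC1 | starting material
13 | (4S)-1-methyl-4-(prop-1-en-2-yl)cyclohexane-1,2-diol (mixture at C1/C2) | C=C(C)[C@@H]1CC(O)C(C)(O)CC1 | intermediate
14 | (3S)-6-oxo-3-(prop-1-en-2-yl)heptanal | C=C(C)[C@H](CC=O)CCC(C)=O | intermediate
15 | 2-hydroxy-2-methyl-5-(prop-1-en-2-yl)cyclopentane-1-carbaldehyde (aldol adduct, mixture at C1/C2, C5 as in 16) | C=C(C)[C@H]1CCC(C)(O)C1C=O | intermediate
16 | (5R)-2-methyl-5-(prop-1-en-2-yl)cyclopent-1-ene-1-carbaldehyde | C=C(C)[C@H]1CCC(C)=C1C=O | intermediate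
17 | (1R,2R,5S)-5-methyl-2-(prop-1-en-2-yl)-6-oxabicyclo[3.1.0]hexane-1-carbaldehyde | C=C(C)[C@H]1CC[C@]2(C)O[C@@]21C=O | intermediate
18 | (1R,2S,5S)-2-hydroxy-2-methyl-5-(prop-1-en-2-yl)cyclopentane-1-carbaldehyde | C=C(C)[C@H]1CC[C@](C)(O)[C@@H]1C=O | intermediate
19 | Knoevenagel adduct of 11 and 18: 4-(cyclopentylmethylidene) triketone, alkene geometry not defined | C=C(C)[C@H]1CC[C@](C)(O)[C@@H]1C=C1C(=O)[C@](C)(CC=C(C)C)C(=O)C(C(=O)CC(C)C)=C1O | intermediate
20 | (6S)-3,5-dihydroxy-4-{[(1R,2S,5S)-2-hydroxy-2-methyl-5-(prop-1-en-2-yl)cyclopentyl]methyl}-6-methyl-2-(3-methylbutanoyl)-6-(3-methylbut-2-en-1-yl)cyclohexa-2,4-dien-1-one | C=C(C)[C@H]1CC[C@](C)(O)[C@@H]1CC1=C(O)[C@](C)(CC=C(C)C)C(=O)C(C(=O)CC(C)C)=C1O | target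

**Step count and risks**

Total steps: 12. Longest linear sequence: 7 steps (1, 2, 3, 4, 5, 7, 12); steps 6 and 8–11 are side branches.

Steps most likely to fail:

Step 7 (proposed new method). The weakly nucleophilic diazoketone may add too slowly to the hindered ketone, and the 1,2-shift may take the wrong course (migration of the quaternary carbon instead of the sp2 carbon). The fallback sets out from 7 and 9 and returns at 10, hence 11. It separates addition and shift with known chemistry: the lithium derivative of 9 (LiN(i-Pr)2, THF, −78 °C) adds to the ketone C1 of 7 to give the α-diazo-β-hydroxy ketone F1. Rh2(OAc)4 (cat., CH2Cl2, 25 °C) then brings about the known ring-enlarging 1,2-shift of 1-(1-diazo-2-oxoalkyl)cycloalkanols to the 2-acyl ketone 10, which is desilylated as in step 7.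

Step 12. Amine-promoted loss of water or retro-aldol cleavage of the β-hydroxy aldehyde may outrun condensation at the hindered aldehyde. The fallback sets out from 11 and returns at 20; it builds the tertiary alcohol after the coupling:
- Cyclopent-2-en-1-one undergoes copper-catalysed asymmetric conjugate addition of isopropenylmagnesium bromide (CuBr·SMe2, chiral ferrocenyl diphosphine), and the enolate is trapped with dimethyl(methylidene)ammonium iodide to give the Mannich base F6.
- N-Methylation and elimination (MeI, then NaHCO3) give the enone F7.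
- Michael addition of 11 to F7 (Et3N cat., THF) gives the ketone F8, whose α-centre settles trans to the isopropenyl group.
- MeMgBr/CeCl3 in excess (the triketone being masked as its dianion) adds to the cyclopentanone from the face opposite the neighbouring side chain and gives 20.

Step 11. Electron transfer may not stop after the epoxide opening (pinacol-type coupling or further reduction of the aldehyde), and the enolate may be protonated from the wrong face without later equilibration. The fallback sets out from 17 and returns at 18; it does the opening at the ester level, where it is established: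
- Pinnick oxidation (NaClO2, NaH2PO4, 2-methylbut-2-ene) gives the epoxy acid F2.
- TMSCHN2 gives the methyl ester F3.
- SmI2 (THF/MeOH) gives the β-hydroxy ester F4.
- LiAlH4 gives the diol F5.
- Selective oxidation of the primary alcohol (TEMPO, PhI(OAc)2) gives 18.

**Further compounds**

F1 | step 7 | 4-(1-diazo-4-methyl-2-oxopentyl)-4-hydroxy-3-[(tert-butyldimethylsilyl)oxy]-5-methyl-5-(3-methylbut-2-en-1-yl)cyclopent-2-en-1-one (quaternary carbon as in 7, carbinol epimers) | CC(C)CC(=O)C(=[N+]=[N-])C1(O)C(O[Si](C)(C)C(C)(C)C)=CC(=O)[C@]1(C)CC=C(C)C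
F2 | step 11 | (1R,2R,5S)-5-methyl-2-(prop-1-en-2-yl)-6-oxabicyclo[3.1.0]hexane-1-carboxylic acid | C=C(C)[C@H]1CC[C@]2(C)O[C@@]21C(=O)O
F3 | step 11 | methyl (1R,2R,5S)-5-methyl-2-(prop-1-en-2-yl)-6-oxabicyclo[3.1.0]hexane-1-carboxylate | C=C(C)[C@H]1CC[C@]2(C)O[C@@]21C(=O)OC
F4 | step 11 | methyl (1R,2S,5S)-2-hydroxy-2-methyl-5-(prop-1-en-2-yl)cyclopentane-1-carboxylate | C=C(C)[C@H]1CC[C@](C)(O)[C@@H]1C(=O)OC
F5 | step 11 | (1S,2S,3S)-2-(hydroxymethyl)-1-methyl-3-(prop-1-en-2-yl)cyclopentan-1-ol | C=C(C)[C@H]1CC[C@](C)(O)[C@@H]1CO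
F6 | step 12 | (2S,3S)-2-[(dimethylamino)methyl]-3-(prop-1-en-2-yl)cyclopentan-1-one | C=C(C)[C@H]1CCC(=O)[C@@H]1CN(C)C
F7 | step 12 | (3R)-2-methylidene-3-(prop-1-en-2-yl)cyclopentan-1-one | C=C(C)[C@H]1CCC(=O)C1=C
F8 | step 12 | (6S)-3,5-dihydroxy-6-methyl-2-(3-methylbutanoyl)-6-(3-methylbut-2-en-1-yl)-4-{[(1R,2S)-5-oxo-2-(prop-1-en-2-yl)cyclopentyl]methyl}cyclohexa-2,4-dien-1-one | C=C(C)[C@H]1CCC(=O)[C@@H]1CC1=C(O)[C@](C)(CC=C(C)C)C(=O)C(C(=O)CC(C)C)=C1O
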